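Cuts, in retrosynthetic order: the C4 ketone goes back to a carbinol; ring C is opened at the O1–C8a aryl ether bond; the C4–C4a bond is cut to a ring A aryllithium and a ring B β-silyloxy aldehyde; the C6–geranyl bond and the C2–C3 (carbinol–allyl) bond are cut last.
Forward order: rings A and B are bought aromatic (5-chlororesorcinol, 3,5-dihydroxybenzaldehyde); geranyl is set at C6, the C2–C3–C4 chain is joined at C4a, ring C is closed last through O1–C8a, then C4 is oxidised and the four MOM ethers are removed.
Enabling feature: C8 is the only hydrogen-bearing carbon of ring A and lies between C8a and the oxygenated C7, so a chlorine on C8a and H–C8 can leave together as a C8–C8a aryne. The C2 oxygen, tethered through C3–C4–C4a, can reach this aryne only at C8a, which fixes the 6-geranyl (not 8-geranyl) pattern and avoids any chalcone.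
Stereochemistry: C2 (S) comes from a Keck allylation of the ring B aldehyde with (S)-BINOL/Ti(OiPr)4. The C2–O bond is never broken afterwards and C4 stays sp3 until ring C exists, so neither retro-aldol cleavage nor elimination can erode it; the C4 carbinol epimers converge on oxidation.

Key step: step 9

Remark: 5-chlororesorcinol, geranyl bromide and 3,5-dihydroxybenzaldehyde are taken as purchasable. Geranyl = (2E)-3,7-dimethylocta-2,6-dien-1-yl, MOM = methoxymethyl, TBS = tert-butyldimethylsilyl; locants C2 to C8a are those of the chromanone of the target.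

Step 1
Reactants: 1 5-chlororesorcinol
Product: 2 1-chloro-3,5-bis(methoxymethoxy)benzene
Conditions: NaH, DMF, 0 °C; MOMCl, 0 °C to rt
Reagents that add atoms: chloromethyl methyl ether, COCCl
Why: Williamson-type O-alkylation of both phenoxides should give the bis-MOM ether, chosen because MOM ethers direct the two later ortho-lithiations and come off under mild acid.

Step 2
Reactants: 2 1-chloro-3,5-bis(methoxymethoxy)benzene; 3 geranyl bromide
Product: 5 5-chloro-2-[(2E)-3,7-dimethylocta-2,6-dien-1-yl]-1,3-bis(methoxymethoxy)benzene, via aryllithium 4 (not isolated)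
Conditions: n-BuLi, THF, −30 °C; CuI (10 mol %), 3, −78 °C to rt
Reagents that add atoms: none
Why: Directed ortho-metalation should occur at the carbon flanked by both MOM ethers (two cooperating directors outweigh chlorine), and copper-assisted SN2 allylation with the primary allylic bromide should keep the E double bond, which places geranyl between the future C5 and C7 oxygens.

Step 3
Reactants: 6 3,5-dihydroxybenzaldehyde
Product: 7 3,5-bis(methoxymethoxy)benzaldehyde
Conditions: NaH, DMF, 0 °C; MOMCl, 0 °C to rt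
Reagents that add atoms: chloromethyl methyl ether, COCCl
Why: Williamson-type O-alkylation of the two phenoxides; the aldehyde has no enolisable hydrogen and should survive.

Step 4
Reactants: 7 3,5-bis(methoxymethoxy)benzaldehyde
Product: 8 (1S)-1-[3,5-bis(methoxymethoxy)phenyl]but-3-en-1-ol
Conditions: (S)-BINOL (20 mol %), Ti(OiPr)4 (10 mol %), 4 Å MS, CH2Cl2; allylSnBu3, −20 °C; aq. NaHCO3
Reagents that add atoms: allyltributylstannane, C=CC[Sn](CCCC)(CCCC)CCCC
Why: Keck asymmetric allylation, in which the (S)-BINOL titanium complex should expose the Si face of the aryl aldehyde to the allylstannane and so give the S carbinol that becomes C2.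

Step 5
Reactants: 8 (1S)-1-[3,5-bis(methoxymethoxy)phenyl]but-3-en-1-ol
Product: 9 tert-butyl{[(1S)-1-[3,5-bis(methoxymethoxy)phenyl]but-3-en-1-yl]oxy}dimethylsilane
Conditions: TBSCl, imidazole, DMF, rt
Reagents that add atoms: tert-butyldimethylsilyl chloride, CC(C)(C)[Si](C)(C)Cl
Why: Standard silylation of the secondary benzylic alcohol, which masks the future ring oxygen during the organolithium addition of step 7.

Step 6
Reactants: 9 tert-butyl{[(1S)-1-[3,5-bis(methoxymethoxy)phenyl]but-3-en-1-yl]oxy}dimethylsilane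
Product: 11 (3S)-3-[3,5-bis(methoxymethoxy)phenyl]-3-[(tert-butyldimethylsilyl)oxy]propanal, via ozonide 10 (not isolated)
Conditions: O3, CH2Cl2, −78 °C; PPh3, −78 °C to rt
Reagents that add atoms: ozone, [O-][O+]=O
Why: Ozonolysis with reductive work-up should cleave the only C=C bond present at this stage (the geranyl-bearing ring A is joined later) to the aldehyde that becomes C4, without touching the C2 centre.

Step 7
Reactants: 5 5-chloro-2-[(2E)-3,7-dimethylocta-2,6-dien-1-yl]-1,3-bis(methoxymethoxy)benzene; 11 (3S)-3-[3,5-bis(methoxymethoxy)phenyl]-3-[(tert-butyldimethylsilyl)oxy]propanal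
Product: 13 (1RS,3S)-3-[3,5-bis(methoxymethoxy)phenyl]-3-[(tert-butyldimethylsilyl)oxy]-1-{6-chloro-3-[(2E)-3,7-dimethylocta-2,6-dien-1-yl]-2,4-bis(methoxymethoxy)phenyl}propan-1-ol, via aryllithium 12 (not isolated)
Conditions: 5, s-BuLi, TMEDA, THF, −78 °C; 11, −78 °C; aq. NH4Cl
Reagents that add atoms: none
Why: Directed ortho-metalation at one of the two symmetry-equivalent ring CH groups flanked by chlorine and a MOM ether, held at −78 °C so that the ortho-chloroaryllithium keeps its LiCl, followed by 1,2-addition to the aldehyde; the new C4 carbinol centre forms as a mixture, which does not matter because C4 is oxidised in step 10.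

Step 8
Reactants: 13 (1RS,3S)-3-[3,5-bis(methoxymethoxy)phenyl]-3-[(tert-butyldimethylsilyl)oxy]-1-{6-chloro-3-[(2E)-3,7-dimethylocta-2,6-dien-1-yl]-2,4-bis(methoxymethoxy)phenyl}propan-1-ol
Product: 14 (1RS,3S)-3-[3,5-bis(methoxymethoxy)phenyl]-1-{6-chloro-3-[(2E)-3,7-dimethylocta-2,6-dien-1-yl]-2,4-bis(methoxymethoxy)phenyl}propane-1,3-diol
Conditions: Bu4NF, THF, 0 °C to rt
Reagents that add atoms: none
Why: Fluoride-induced desilylation should free the C2 hydroxyl under non-acidic conditions, which the acid-labile, electron-rich benzylic C4 carbinol and the MOM ethers tolerate.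

Step 9
Reactants: 14 (1RS,3S)-3-[3,5-bis(methoxymethoxy)phenyl]-1-{6-chloro-3-[(2E)-3,7-dimethylocta-2,6-dien-1-yl]-2,4-bis(methoxymethoxy)phenyl}propane-1,3-diol
Product: 18 (2S,4RS)-2-[3,5-bis(methoxymethoxy)phenyl]-6-[(2E)-3,7-dimethylocta-2,6-dien-1-yl]-5,7-bis(methoxymethoxy)-3,4-dihydro-2H-chromen-4-ol, via chloroaryllithium 15 (not isolated), via aryne 16 (not isolated), via lithiochroman 17 (not isolated)
Conditions: LiTMP (from n-BuLi and 2,2,6,6-tetramethylpiperidine, 4 equiv), THF, −78 °C to rt; aq. NH4Cl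
Reagents that add atoms: none
Why: LiTMP should first form the dilithium dialkoxide and then remove the only ring A proton, H–C8, which is acidified by the chlorine on C8a and the MOM ether on C7; the ortho-chloroaryllithium 15 loses LiCl on warming to give the C8–C8a aryne 16, the C2 alkoxide adds to C8a, and the 8-lithiochroman 17 is protonated on work-up. The closest known reaction type is the amide-base aryne ring closure of ω-(halophenyl)alkanols to chromans and dihydrobenzofurans (benzyne cyclisation). Ring C closes in a 6-exo-dig mode, the attacked aryne carbon C8a lying inside the new ring and C8 outside it. No stereocenter is made: C2 stays S because only its oxygen reacts and the C2–O bond remains intact, and the C4 carbinol mixture converges in step 10. The step needs attack at C8a and not at C8, which is secured both by the six-membered transition state and by the inductive pull of the C7 oxygen (nucleophiles add meta to the alkoxy group of 3-alkoxyarynes, leaving the carbanion next to oxygen); the C4 alkoxide cannot compete because it could only close a four-membered ring, and with C4 sp3 neither retro-aldol cleavage nor E1cB loss of the C2 oxygen is possible. A hindered lithium amide is used in place of an alkyllithium so that the ring B proton between two MOM ethers, which lacks halogen activation, stays in place and the amine by-product adds only slowly to the aryne.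

Step 10
Reactants: 18 (2S,4RS)-2-[3,5-bis(methoxymethoxy)phenyl]-6-[(2E)-3,7-dimethylocta-2,6-dien-1-yl]-5,7-bis(methoxymethoxy)-3,4-dihydro-2H-chromen-4-ol
Product: 19 (2S)-2-[3,5-bis(methoxymethoxy)phenyl]-6-[(2E)-3,7-dimethylocta-2,6-dien-1-yl]-5,7-bis(methoxymethoxy)-2,3-dihydro-4H-chromen-4-one
Conditions: Dess–Martin periodinane, CH2Cl2, 0 °C to rt
Reagents that add atoms: none
Why: Dess–Martin oxidation of the secondary benzylic alcohol should turn both C4 epimers into the one ketone under near-neutral conditions that leave the geranyl alkenes, the MOM ethers and the base-sensitive C2 centre alone.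

Step 11
Reactants: 19 (2S)-2-[3,5-bis(methoxymethoxy)phenyl]-6-[(2E)-3,7-dimethylocta-2,6-dien-1-yl]-5,7-bis(methoxymethoxy)-2,3-dihydro-4H-chromen-4-one
Product: 20 Schizolaenone C [(2S)-2-(3,5-dihydroxyphenyl)-6-[(2E)-3,7-dimethylocta-2,6-dien-1-yl]-5,7-dihydroxy-2,3-dihydro-4H-chromen-4-one]
Conditions: HCl (1.25 M in MeOH), 40 °C
Reagents that add atoms: none
Why: Acid-catalysed acetal exchange with methanol should remove all four MOM groups as dimethoxymethane; the mild temperature is chosen so that the phenols flanking the geranyl group do not add to its double bond and the 5-hydroxyflavanone keeps its C2 configuration.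

Compound list
1 | 5-chlororesorcinol (5-chlorobenzene-1,3-diol) | Oc1cc(O)cc(Cl)c1 | starting material
2 | 1-chloro-3,5-bis(methoxymethoxy)benzene | COCOc1cc(Cl)cc(OCOC)c1 | intermediate
3 | geranyl bromide [(2E)-1-bromo-3,7-dimethylocta-2,6-diene] | CC(C)=CCC/C(C)=C/CBr | starting material
4 | [4-chloro-2,6-bis(methoxymethoxy)phenyl]lithium | [Li]c1c(OCOC)cc(Cl)cc1OCOC | intermediate
5 | 5-chloro-2-[(2E)-3,7-dimethylocta-2,6-dien-1-yl]-1,3-bis(methoxymethoxy)benzene | CC(C)=CCC/C(C)=C/Cc1c(OCOC)cc(Cl)cc1OCOC | intermediate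
6 | 3,5-dihydroxybenzaldehyde | O=Cc1cc(O)cc(O)c1 | starting material
7 | 3,5-bis(methoxymethoxy)benzaldehyde | O=Cc1cc(OCOC)cc(OCOC)c1 | intermediate
8 | (1S)-1-[3,5-bis(methoxymethoxy)phenyl]but-3-en-1-ol | C=CC[C@H](O)c1cc(OCOC)cc(OCOC)c1 | intermediate
9 | tert-butyl{[(1S)-1-[3,5-bis(methoxymethoxy)phenyl]but-3-en-1-yl]oxy}dimethylsilane | C=CC[C@H](O[Si](C)(C)C(C)(C)C)c1cc(OCOC)cc(OCOC)c1 | intermediate
10 | 3-{(2S)-2-[3,5-bis(methoxymethoxy)phenyl]-2-[(tert-butyldimethylsilyl)oxy]ethyl}-1,2,4-trioxolane (ozonide, epimers at the ring carbon) | C1(C[C@H](O[Si](C)(C)C(C)(C)C)c2cc(OCOC)cc(OCOC)c2)OCOO1 | intermediate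
11 | (3S)-3-[3,5-bis(methoxymethoxy)phenyl]-3-[(tert-butyldimethylsilyl)oxy]propanal | O=CC[C@H](O[Si](C)(C)C(C)(C)C)c1cc(OCOC)cc(OCOC)c1 | intermediate
12 | {6-chloro-3-[(2E)-3,7-dimethylocta-2,6-dien-1-yl]-2,4-bis(methoxymethoxy)phenyl}lithium | CC(C)=CCC/C(C)=C/Cc1c(OCOC)cc(Cl)c([Li])c1OCOC | intermediate
13 | (1RS,3S)-3-[3,5-bis(methoxymethoxy)phenyl]-3-[(tert-butyldimethylsilyl)oxy]-1-{6-chloro-3-[(2E)-3,7-dimethylocta-2,6-dien-1-yl]-2,4-bis(methoxymethoxy)phenyl}propan-1-ol | CC(C)=CCC/C(C)=C/Cc1c(OCOC)cc(Cl)c(C(O)C[C@H](O[Si](C)(C)C(C)(C)C)c2cc(OCOC)cc(OCOC)c2)c1OCOC | intermediate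
14 | (1RS,3S)-3-[3,5-bis(methoxymethoxy)phenyl]-1-{6-chloro-3-[(2E)-3,7-dimethylocta-2,6-dien-1-yl]-2,4-bis(methoxymethoxy)phenyl}propane-1,3-diol | CC(C)=CCC/C(C)=C/Cc1c(OCOC)cc(Cl)c(C(O)C[C@H](O)c2cc(OCOC)cc(OCOC)c2)c1OCOC | intermediate
15 | dilithium dialkoxide of 14 lithiated at the ring A carbon between chlorine and the MOM ether (future C8) | CC(C)=CCC/C(C)=C/Cc1c(OCOC)c([Li])c(Cl)c(C(O[Li])C[C@H](O[Li])c2cc(OCOC)cc(OCOC)c2)c1OCOC | intermediate
16 | aryne formed from 15 by loss of LiCl (triple bond between the future C8 and C8a), as its dilithium dialkoxide | CC(C)=CCC/C(C)=C/CC1=C(OCOC)C#CC(C(O[Li])C[C@H](O[Li])c2cc(OCOC)cc(OCOC)c2)=C1OCOC | intermediate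
17 | (2S,4RS)-8-lithio derivative of 18 as its lithium 4-alkoxide | CC(C)=CCC/C(C)=C/Cc1c(OCOC)c([Li])c2c(c1OCOC)C(O[Li])C[C@@H](c1cc(OCOC)cc(OCOC)c1)O2 | intermediate
18 | (2S,4RS)-2-[3,5-bis(methoxymethoxy)phenyl]-6-[(2E)-3,7-dimethylocta-2,6-dien-1-yl]-5,7-bis(methoxymethoxy)-3,4-dihydro-2H-chromen-4-ol | CC(C)=CCC/C(C)=C/Cc1c(OCOC)cc2c(c1OCOC)C(O)C[C@@H](c1cc(OCOC)cc(OCOC)c1)O2 | intermediate
19 | (2S)-2-[3,5-bis(methoxymethoxy)phenyl]-6-[(2E)-3,7-dimethylocta-2,6-dien-1-yl]-5,7-bis(methoxymethoxy)-2,3-dihydro-4H-chromen-4-one | CC(C)=CCC/C(C)=C/Cc1c(OCOC)cc2c(c1OCOC)C(=O)C[C@@H](c1cc(OCOC)cc(OCOC)c1)O2 | intermediate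
20 | Schizolaenone C [(2S)-2-(3,5-dihydroxyphenyl)-6-[(2E)-3,7-dimethylocta-2,6-dien-1-yl]-5,7-dihydroxy-2,3-dihydro-4H-chromen-4-one] | CC(C)=CCC/C(C)=C/Cc1c(O)cc2c(c1O)C(=O)C[C@@H](c1cc(O)cc(O)c1)O2 | target

Total steps: 11. Longest linear sequence: 9 steps (steps 3 to 11, from 6); the ring A branch (steps 1 and 2) joins at step 7.

Steps most likely to fail

Step 9. The aryne may be diverted by addition of tetramethylpiperidine or by hydride transfer from the C2 carbinol, or it may not form at all if metalation goes to the benzylic–allylic CH2 of the geranyl group instead of C8. The fallback sets out from 14 and makes the same O1–C8a bond by palladium-catalysed intramolecular etherification of the aryl chloride with the C2 hydroxyl (Pd(OAc)2, 2-(di-tert-butylphosphino)-1,1′-binaphthyl, Cs2CO3, toluene, 80 °C). This Buchwald–Hartwig-type C–O coupling is known to close chromans from secondary alcohols with retention, and the C4 hydroxyl again cannot cyclise. The fallback comes back to the route at 18 and makes no compound outside the list (none F0).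

Step 7. Addition of the di-ortho-substituted aryllithium to the enolisable β-silyloxy aldehyde may be slow, which would open the way to enolisation, β-elimination of silanolate and loss of LiCl from the aryllithium. The fallback reverses the polarity and forms the C3–C4 bond by an aldol reaction. Setting out from 5, the aryllithium 12 is quenched with DMF, a fast and non-enolisable electrophile, to give 6-chloro-3-[(2E)-3,7-dimethylocta-2,6-dien-1-yl]-2,4-bis(methoxymethoxy)benzaldehyde F1. Ring B is brought in as a methyl ketone made from 7: MeMgBr addition should give 1-[3,5-bis(methoxymethoxy)phenyl]ethanol F2, and Dess–Martin oxidation 1-[3,5-bis(methoxymethoxy)phenyl]ethanone F3. The lithium enolate of F3 (LDA, THF, −78 °C) should add to F1 to give the racemic aldol 3-{6-chloro-3-[(2E)-3,7-dimethylocta-2,6-dien-1-yl]-2,4-bis(methoxymethoxy)phenyl}-3-hydroxy-1-[3,5-bis(methoxymethoxy)phenyl]propan-1-one F4. Noyori transfer hydrogenation of its unhindered aryl ketone (RuCl[(S,S)-TsDPEN](p-cymene), HCO2H/Et3N) should then set C2 (S) under catalyst control. The fallback comes back to the route at 14, so that 13 and step 8 are bypassed.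

Step 4. Facial selectivity in the allyl transfer may be incomplete, which would leave an enantiomeric impurity that is carried to the target. The fallback sets C2 by asymmetric ketone reduction instead of C–C bond formation. Setting out from 7, Roskamp homologation (ethyl diazoacetate, SnCl2 10 mol %, CH2Cl2) should give ethyl 3-[3,5-bis(methoxymethoxy)phenyl]-3-oxopropanoate F5. Noyori transfer hydrogenation (RuCl[(S,S)-TsDPEN](p-cymene), HCO2H/Et3N) should give ethyl (3S)-3-[3,5-bis(methoxymethoxy)phenyl]-3-hydroxypropanoate F6. Silylation (TBSCl, imidazole) should give ethyl (3S)-3-[3,5-bis(methoxymethoxy)phenyl]-3-[(tert-butyldimethylsilyl)oxy]propanoate F7, and i-Bu2AlH in CH2Cl2 at −78 °C should reduce the ester to the aldehyde. The fallback comes back to the route at 11, so that 8 to 10 are bypassed.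

Further compounds
F0 | step 9 | none | none
F1 | step 7 | 6-chloro-3-[(2E)-3,7-dimethylocta-2,6-dien-1-yl]-2,4-bis(methoxymethoxy)benzaldehyde | CC(C)=CCC/C(C)=C/Cc1c(OCOC)cc(Cl)c(C=O)c1OCOC
F2 | step 7 | (1RS)-1-[3,5-bis(methoxymethoxy)phenyl]ethanol | CC(O)c1cc(OCOC)cc(OCOC)c1
F3 | step 7 | 1-[3,5-bis(methoxymethoxy)phenyl]ethanone | CC(=O)c1cc(OCOC)cc(OCOC)c1
F4 | step 7 | (3RS)-3-{6-chloro-3-[(2E)-3,7-dimethylocta-2,6-dien-1-yl]-2,4-bis(methoxymethoxy)phenyl}-3-hydroxy-1-[3,5-bis(methoxymethoxy)phenyl]propan-1-one | CC(C)=CCC/C(C)=C/Cc1c(OCOC)cc(Cl)c(C(O)CC(=O)c2cc(OCOC)cc(OCOC)c2)c1OCOC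
F5 | step 4 | ethyl 3-[3,5-bis(methoxymethoxy)phenyl]-3-oxopropanoate | CCOC(=O)CC(=O)c1cc(OCOC)cc(OCOC)c1
F6 | step 4 | ethyl (3S)-3-[3,5-bis(methoxymethoxy)phenyl]-3-hydroxypropanoate | CCOC(=O)C[C@H](O)c1cc(OCOC)cc(OCOC)c1
F7 | step 4 | ethyl (3S)-3-[3,5-bis(methoxymethoxy)phenyl]-3-[(tert-butyldimethylsilyl)oxy]propanoate | CCOC(=O)C[C@H](O[Si](C)(C)C(C)(C)C)c1cc(OCOC)cc(OCOC)c1
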